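Starting material leaves these flasks slowly, and the books of the two earlier runs do not balance on the products.

| flask | starting material | protic impurity | remark | time |
|---|---|---|---|---|
| gamma | 1 M | 0.13 M | run made earlier |  |
| delta | 1 M | 0.30 M | run made earlier |  |
| south-east | 1.0 M | 0.200 M |  | 10 min |
| east | 1.0 M | 0.200 M |  | 12 min |

| run | time / min | isomer of the product / % | starting material / % | target / % |
|---|---|---|---|---|
| gamma | 1.00 | 0.6 | 92.7 | 4.9 |
| gamma | 2.00 | 1.4 | 86.0 | 9.6 |
| gamma | 3.00 | 1.1 | 80.2 | 13.0 |
| gamma | 6.00 | 2.8 | 66.3 | 24.8 |
| gamma | 12.0 | 3.5 | 47.4 | 39.1 |
| delta | 1.00 | 0.6 | 91.2 | 4.9 |
| delta | 3.00 | 0.3 | 75.1 | 13.4 |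
| delta | 6.00 | 2.9 | 59.7 | 23.3 |
| delta | 8.00 | 2.4 | 52.0 | 28.3 |
| delta | 12.0 | 3.6 | 40.9 | 35.3 |

(standard deviation of a reading: 0.5 percentage points)

* which of these there is most of at the end, counted by the starting material in it, south-east (isomer of the product / target / starting material)
* which of these there is most of at the end, counted by the starting material in it, east (isomer of the product / target / starting material)
* the largest of these amounts at the end, in percent of the starting material charged, south-east
* the largest of these amounts at the end, in percent of the starting material charged, east

The ledger is struck at the last reading of each run. In gamma, starting material, target and isomer of the product fall short of the charge by 0.100 M, and in delta by 0.202 M, twice as much. This reckoning charges each gap to the protic impurity, mole for mole, which makes the impurity the limiting reagent of that loss. The fraction of impurity left is then 0.231 in gamma and 0.327 in delta.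

This reckoning lets the logarithm of that fraction fall in proportion to the exposure, the area under the starting-material curve, taken as a logarithmic mean: 507 M·s in gamma and 476 M·s in delta. The two runs give 0.00289 L mol⁻¹ s⁻¹ and 0.00235 L mol⁻¹ s⁻¹, with mean 0.00262 L mol⁻¹ s⁻¹, the quench constant: the fall of the logarithm of the impurity's fraction left per unit of exposure. Target plus isomer of the product, per unit of exposure, average 0.0497 min⁻¹.

For east, a trial fraction left of 44.1 %, the mean of the two last readings, gives an exposure of 492 M·s. The books of east then read 40.8 % made, 14.5 % quenched and 44.8 % left. For south-east, scaling the logarithm of that fraction to the shorter time gives a trial of 51.2 % and an exposure of 437 M·s. Its books read 36.2 % made, 13.6 % quenched and 50.1 % left. With target and isomer of the product counted together as made, starting material stays the largest entry in both south-east and east.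

The forecast, holding that “the impurity appears to destroy starting material”, names starting material in south-east at 49.5 % and starting material in east at 44.7 %.

The largest amount is starting material in south-east, 50.0 % against the reckoned 50.1 %, and starting material in east, 45.2 % against 44.8 %.

    isomer of the product ⇌ starting material (k = 0.00170 s⁻¹)
    target ⇌ isomer of the product (K = 0.0840, k = 0.00650 s⁻¹)
    starting material + protic impurity → quenched substrate (k = 0.00260 L mol⁻¹ s⁻¹)
    starting material ⇌ target (K = 2.50, k = 6.30 × 10⁻⁴ s⁻¹)

The gap is the quenched substrate, 13.3 % in south-east, where 34 % of the impurity's charge remains. The quench constant, applied to the exposure from the south-east result, gives 32.2 % of the impurity left. On the neighbouring flask, south-east read at 6.0 min with 63.4 % of its starting material left, the same constant gives 46.9 %, and that flask has 48 % of its impurity charge left.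

The readings were generated by integration on assumed constants; noise was put on by code.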